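**Strategy.** The route rests on cutting the C9–C10 bond of the cis-fused hexahydroisobenzofuran and moving the furan oxygen back to C12. The tetrahydrofuran (O, C2, C1, C10, C9) is formed by contraction of the dihydropyran ring (O, C2, C1, C10, C11, C12) of a 2-oxabicyclo[2.2.2]oct-5-ene. A diazoacetate held on the C3 oxygen gives a copper carbenoid that the bridging ether oxygen captures; the oxonium ylide then undergoes a [2,3]-sigmatropic shift. In one operation this forms C9–C10, transfers the C2/C12 bridge geometry to the cis C1/C10 ring fusion and leaves the C11=C12 alkene for the acetoxy group. The precursor comes from an auxiliary-controlled isoprene Diels–Alder adduct by cineole-type selenoetherification.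

Key step: step 12

Remark: locants C1–C20 are the asbestinin locants of the target (C1/C10 ring fusion; C2 and C9 next to the furan oxygen; C3 the methylated oxepane carbon; C6 OMe; C7 Me; C11 OAc; C12 Me; C14–C15(Me)–C16H2–O). TBDPS = tert-butyldiphenylsilyl.
Assumption: but-3-en-1-ylmagnesium bromide (18, THF solution) and (2-methylallyl) phenyl sulfone (24) are purchased.

**Step 1**
Reactants: 1 (R)-4-benzyl-1,3-oxazolidin-2-one; 2 2-(diethoxyphosphoryl)acetic acid
Product: 4 phosphonate imide, via mixed pivalic anhydride 3 (not isolated)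
Conditions: PivCl, Et3N, THF, −20 °C; then 1, LiCl, −20 °C → rt
Reagents that add atoms: none
Why: Mixed-anhydride N-acylation of the oxazolidinone (LiCl/Et3N activation) loads the phosphonoacetate on the auxiliary, and no stereocenter is formed.

**Step 2**
Reactants: 5 methyl (S)-3-hydroxy-2-methylpropanoate
Product: 6 TBDPS ether of 5
Conditions: TBDPSCl, imidazole, DMF, 0 °C → rt
Reagents that add atoms: tert-butyl(chloro)diphenylsilane, CC(C)(C)[Si](Cl)(c1ccccc1)c1ccccc1
Why: Silylation of the primary C16 hydroxyl gives an ether that should survive the acid, base, hydride and organometallic steps, and C15 is untouched.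

**Step 3**
Reactants: 6 TBDPS ester; 4 phosphonate imide
Product: 8 (E)-enoyl imide, via aldehyde 7 (not isolated)
Conditions: DIBAL-H, CH2Cl2, −78 °C; then sodium salt of 4 (NaH, THF), −78 °C → rt
Reagents that add atoms: none
Why: Half-reduction of the ester followed by Horner–Wadsworth–Emmons olefination in the same flask avoids handling the epimerisable α-methyl aldehyde and should give the E-alkene from the stabilised phosphonate.

**Step 4**
Reactants: 8 (E)-enoyl imide; 9 isoprene
Product: 10 Diels–Alder adduct
Conditions: Et2AlCl, excess 9, CH2Cl2, −30 °C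
Reagents that add atoms: none
Why: Auxiliary-controlled Lewis-acid Diels–Alder reaction in which the Al-chelated s-cis acyl imide is attacked on the face opposite the benzyl group, setting C1 and C14 (trans, from the E-alkene), while the "para" orientation of isoprene puts the methyl-bearing C12 1,4 to C1.

**Step 5**
Reactants: 10 Diels–Alder adduct
Product: 11 primary alcohol
Conditions: LiBH4, H2O (1 equiv), Et2O, 0 °C
Reagents that add atoms: none
Why: Reductive cleavage of the N-acyl oxazolidinone gives the primary alcohol and returns the auxiliary without touching C1.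

**Step 6**
Reactants: 11 primary alcohol
Product: 12 aldehyde
Conditions: Dess–Martin periodinane, NaHCO3, CH2Cl2, 0 °C → rt
Reagents that add atoms: none
Why: Buffered Dess–Martin oxidation gives the aldehyde without epimerisation, the trans C1/C14 arrangement being the stable one in any case.

**Step 7**
Reactants: 12 aldehyde; 13 ethyl vinyl ether
Product: 15 α-hydroxy methyl ketone, via enol ether adduct 14 (not isolated)
Conditions: 13, t-BuLi, THF, −78 → 0 °C; then 12, −78 °C; then 0.5 M HCl, THF, 0 °C
Reagents that add atoms: water, O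
Why: Addition of the acyl-anion equivalent 1-ethoxyvinyllithium under Felkin–Anh control, with the branched C14 arm anti to the nucleophile, should set C2, and mild hydrolysis of the enol ether unveils the C3 methyl ketone.

**Step 8**
Reactants: 15 α-hydroxy methyl ketone
Product: 17 bicyclic allylic ether ketone, via selenide 16 (not isolated)
Conditions: PhSeCl, CH2Cl2, −78 °C; then pyridine, 30% H2O2, 0 °C → rt
Reagents that add atoms: none
Why: Markovnikov anti selenoetherification (as in the cyclisation of α-terpineol-type alcohols) joins the C2 oxygen to tertiary C12 on the face of the C1 side chain, fixing C12 by the bridge, and selenoxide syn-elimination can only run toward C10, giving the C10=C11 allylic ether.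

**Step 9**
Reactants: 17 bicyclic ketone; 18 but-3-en-1-ylmagnesium bromide
Product: 19 tertiary alcohol
Conditions: MgBr2·OEt2, CH2Cl2, −78 °C; then 18
Reagents that add atoms: none
Why: Cram-chelate Grignard addition in which magnesium bridges the ketone and ring-ether oxygens and the nucleophile enters from the open face anti to the C1 bridgehead, which sets the C3 quaternary carbinol.

**Step 10**
Reactants: 19 tertiary alcohol
Product: 20 bromoacetate
Conditions: BrCH2COBr, pyridine, DMAP (cat.), CH2Cl2, 0 °C → rt
Reagents that add atoms: bromoacetyl bromide, BrCC(Br)=O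
Why: O-acylation of the hindered tertiary alcohol with the reactive acid bromide installs the handle for diazo formation.

**Step 11**
Reactants: 20 bromoacetate
Product: 21 diazoacetate
Conditions: TsNHNHTs, DBU, THF, 0 °C
Reagents that add atoms: N,N'-ditosylhydrazine, Cc1ccc(cc1)S(=O)(=O)NNS(=O)(=O)c1ccc(C)cc1
Why: Diazo formation from a bromoacetate with N,N'-ditosylhydrazine (N-alkylation, then double sulfinate elimination) should spare the alkenes and the silyl ether.

**Step 12**
Reactants: 21 diazoacetate
Product: 23 bridged lactone, via oxonium ylide 22 (not isolated)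
Conditions: Cu(hfacac)2 (cat.), CH2Cl2, reflux, slow addition of 21
Reagents that add atoms: none
Why: Proposed new method: Cu(II) decomposes the diazoacetate to a carbenoid that is captured by the lone pair of the bridging ether oxygen syn to the C10=C11 bridge (the only one the endo C3 tether can reach), giving oxonium ylide 22, whose carbon C9 then bonds to C10 while O–C12 breaks and the alkene moves to C11=C12 in a [2,3]-sigmatropic shift (an allyl cation/enolate ion pair would collapse at the same secondary terminus). The closest known reactions are Cu- or Rh-catalysed oxonium ylide formation/[2,3] rearrangement of allylic ethers and the ring-contracting [2,3] shifts of cyclic allylic ammonium and sulfonium ylides (tetrahydropyridinium ylide to 3-vinylpyrrolidine), but an endocyclic, bridged allylic ether has not been used in this way. The six-membered lactone ring closes by O→carbenoid bond formation (six-membered ylide), and the tetrahydrofuran closes by C9–C10 bond formation through the five-membered envelope transition state of the suprafacial shift, which contracts the dihydropyran (O, C2, C1, C10, C11, C12) by one atom. C10 is set by the ether bridge, since the new bond must form on the face the oxygen leaves, cis to C2, which gives the cis C1/C10 fusion; C9 is set by the tether, since the bridged lactone can only form with its carbonyl cis to C3 across the furan oxygen. The step needs ylide formation to beat C–H insertion and cyclopropanation and the [2,3] path to beat a [1,2] shift; the six-membered ylide geometry, the electrophilic copper catalyst, the remote butenyl alkene (a seven-membered ring would be needed to cyclopropanate it) and the strain released on opening the bicyclo[2.2.2] system should secure this.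

**Step 13**
Reactants: 23 bridged lactone; 24 (2-methylallyl) phenyl sulfone
Product: 26 C9-methallyl diene, via lithium carboxylate 25 (not isolated)
Conditions: LiOH·H2O, THF/H2O, 0 °C → rt; evaporation; then 24, [Ir(dF(CF3)ppy)2(dtbbpy)]PF6 (cat.), DMSO, blue LEDs, rt
Reagents that add atoms: none
Why: Saponification frees the α-alkoxy carboxylate, whose photoredox decarboxylation gives the C9 α-oxy radical, and radical allylation with the allyl sulfone (addition, then β-sulfonyl fragmentation) should take place on the convex face of the cis-fused bicycle, anti to C11, so that C9 is reset with C8 cis to the C2 side chain.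

**Step 14**
Reactants: 26 C9-methallyl diene
Product: 27 (Z)-oxonene
Conditions: second-generation Ru benzylidene–NHC metathesis catalyst (cat.), toluene (high dilution), 80 °C
Reagents that add atoms: none
Why: Ring-closing metathesis of the butenyl and methallyl alkenes closes the nine-membered ring, in which the trisubstituted C6=C7 alkene can only be Z.

**Step 15**
Reactants: 27 (Z)-oxonene
Product: 30 C3/C6 diol, via silyl ether 28 (not isolated), via cyclic siloxane 29 (not isolated)
Conditions: Me2SiHCl, Et3N, CH2Cl2, 0 °C → rt; then Pt(0)–divinyltetramethyldisiloxane (cat.), toluene, 60 °C; then KF, KHCO3, 30% H2O2, THF/MeOH, 40 °C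
Reagents that add atoms: hydrogen peroxide, OO
Why: Tethered Pt-catalysed hydrosilylation delivers Si to C6 and H to C7 syn on the only alkene face the C3–O–Si tether can reach (six-membered oxasilacycle), and Tamao–Fleming oxidation replaces Si by OH with retention, so C6 and C7 are both set relative to C3.

**Step 16**
Reactants: 30 C3/C6 diol
Product: 31 C6 methyl ether
Conditions: Me3O·BF4, 1,8-bis(dimethylamino)naphthalene, CH2Cl2, rt
Reagents that add atoms: trimethyloxonium tetrafluoroborate, C[O+](C)C.F[B-](F)(F)F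
Why: O-methylation with the oxonium salt and a hindered amine base should be selective for the secondary C6 hydroxyl over the tertiary C3 hydroxyl.

**Step 17**
Reactants: 31 C6 methyl ether
Product: 32 C16 primary alcohol
Conditions: TBAF, THF, rt
Reagents that add atoms: none
Why: Fluoride cleavage of the silyl ether frees the primary C16 alcohol.

**Step 18**
Reactants: 32 C16 primary alcohol
Product: 34 tetracyclic alkene, via triflate 33 (not isolated)
Conditions: Tf2O, 2,6-lutidine, CH2Cl2, −78 → 0 °C
Reagents that add atoms: none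
Why: Selective triflation of the primary alcohol followed by intramolecular Williamson-type displacement by the tertiary C3 hydroxyl (7-exo-tet) closes the oxepane without touching a stereocenter.

**Step 19**
Reactants: 34 tetracyclic alkene
Product: 36 11-epi alcohol, via alkylborane 35 (not isolated)
Conditions: BH3·THF, THF, 0 °C → rt; then NaOH, 30% H2O2, 0 °C
Reagents that add atoms: hydrogen peroxide, OO
Why: Hydroboration–oxidation of the only remaining alkene adds boron to C11 and hydrogen to C12 syn on the convex face away from the tetrahydrofuran, which sets C12 (methyl toward the concave face) and gives the C11 epimer of the required alcohol.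

**Step 20**
Reactants: 36 11-epi alcohol
Product: 37 C11 ketone
Conditions: Dess–Martin periodinane, NaHCO3, CH2Cl2, 0 °C → rt
Reagents that add atoms: none
Why: Buffered Dess–Martin oxidation gives the ketone without epimerising the adjacent axial C12 methyl.

**Step 21**
Reactants: 37 C11 ketone
Product: 38 C11 alcohol
Conditions: NaBH4, MeOH, −20 °C
Reagents that add atoms: none
Why: Axial hydride delivery by the small borohydride, from the face opposite the axial C12 methyl and C10–C9 bond, should give the equatorial alcohol with the target configuration (net inversion at C11).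

**Step 22**
Reactants: 38 C11 alcohol
Product: 39 target CNP0289153.2
Conditions: Ac2O, pyridine, DMAP (cat.), CH2Cl2, rt
Reagents that add atoms: acetic anhydride, CC(=O)OC(C)=O
Why: DMAP-catalysed acetylation of the only free hydroxyl completes the target.

**Compound list**

1 | (R)-4-benzyl-1,3-oxazolidin-2-one | O=C1N[C@H](Cc2ccccc2)CO1 | starting material
2 | 2-(diethoxyphosphoryl)acetic acid | CCOP(=O)(CC(O)=O)OCC | starting material
3 | 2-(diethoxyphosphoryl)acetic pivalic anhydride | CCOP(=O)(CC(=O)OC(=O)C(C)(C)C)OCC | intermediate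
4 | diethyl {2-[(4R)-4-benzyl-2-oxo-1,3-oxazolidin-3-yl]-2-oxoethyl}phosphonate | CCOP(=O)(CC(=O)N1[C@H](Cc2ccccc2)COC1=O)OCC | intermediate
5 | methyl (S)-3-hydroxy-2-methylpropanoate | OC[C@H](C)C(=O)OC | starting material
6 | methyl (S)-3-(TBDPS-oxy)-2-methylpropanoate | CC(C)(C)[Si](c1ccccc1)(c1ccccc1)OC[C@H](C)C(=O)OC | intermediate
7 | (S)-3-(TBDPS-oxy)-2-methylpropanal | CC(C)(C)[Si](c1ccccc1)(c1ccccc1)OC[C@H](C)C=O | intermediate
8 | (4R)-4-benzyl-3-[(2E,4R)-4-methyl-5-(TBDPS-oxy)pent-2-enoyl]-1,3-oxazolidin-2-one | CC(C)(C)[Si](c1ccccc1)(c1ccccc1)OC[C@H](C)/C=C/C(=O)N1[C@H](Cc2ccccc2)COC1=O | intermediate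
9 | isoprene (2-methylbuta-1,3-diene) | CC(=C)C=C | starting material
10 | N-acyl oxazolidinone of trans-4-methyl-6-[(2R)-1-(TBDPS-oxy)propan-2-yl]cyclohex-3-ene-1-carboxylic acid (ring CH carbons = C1 and C14) | CC(C)(C)[Si](c1ccccc1)(c1ccccc1)OC[C@H](C)[C@@H]1CC(C)=CC[C@H]1C(=O)N1[C@H](Cc2ccccc2)COC1=O | intermediate
11 | corresponding cyclohexenylmethanol (C2 as CH2OH) | CC(C)(C)[Si](c1ccccc1)(c1ccccc1)OC[C@H](C)[C@@H]1CC(C)=CC[C@H]1CO | intermediate
12 | corresponding cyclohexenecarbaldehyde (C2 as CHO) | CC(C)(C)[Si](c1ccccc1)(c1ccccc1)OC[C@H](C)[C@@H]1CC(C)=CC[C@H]1C=O | intermediate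
13 | ethyl vinyl ether | CCOC=C | starting material
14 | C2 carbinol bearing a 1-ethoxyvinyl group (Felkin adduct) | CC(C)(C)[Si](c1ccccc1)(c1ccccc1)OC[C@H](C)[C@@H]1CC(C)=CC[C@H]1[C@H](O)C(=C)OCC | intermediate
15 | α-hydroxy methyl ketone (C2 carbinol, C3 ketone) | CC(C)(C)[Si](c1ccccc1)(c1ccccc1)OC[C@H](C)[C@@H]1CC(C)=CC[C@H]1[C@H](O)C(C)=O | intermediate
16 | 2-oxabicyclo[2.2.2]octane with C2–O–C12 bridge and 11-phenylselanyl group anti to the oxygen | CC(C)(C)[Si](c1ccccc1)(c1ccccc1)OC[C@H](C)[C@@H]1C[C@]2(C)[C@H]([Se]c3ccccc3)C[C@H]1[C@@H](C(C)=O)O2 | intermediate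
17 | 3-acetyl-1-methyl-2-oxabicyclo[2.2.2]oct-5-ene, acetyl endo (syn to the C10=C11 bridge), C14 side chain anti to the oxygen bridge | CC(C)(C)[Si](c1ccccc1)(c1ccccc1)OC[C@H](C)[C@@H]1C[C@]2(C)C=C[C@H]1[C@@H](C(C)=O)O2 | intermediate
18 | but-3-en-1-ylmagnesium bromide | C=CCC[Mg]Br | starting material
19 | tertiary alcohol at C3 (methyl, butenyl) on the bicyclic allylic ether | CC(C)(C)[Si](c1ccccc1)(c1ccccc1)OC[C@H](C)[C@@H]1C[C@]2(C)C=C[C@H]1[C@@H]([C@@](C)(O)CCC=C)O2 | intermediate
20 | bromoacetate of 19 | CC(C)(C)[Si](c1ccccc1)(c1ccccc1)OC[C@H](C)[C@@H]1C[C@]2(C)C=C[C@H]1[C@@H]([C@@](C)(OC(=O)CBr)CCC=C)O2 | intermediate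
21 | diazoacetate of 19 | CC(C)(C)[Si](c1ccccc1)(c1ccccc1)OC[C@H](C)[C@@H]1C[C@]2(C)C=C[C@H]1[C@@H]([C@@](C)(OC(=O)C=[N+]=[N-])CCC=C)O2 | intermediate
22 | bicyclic oxonium ylide (ring oxygen bonded to C2, C12 and the ylide carbon C9) | CC(C)(C)[Si](c1ccccc1)(c1ccccc1)OC[C@H](C)[C@@H]1C[C@]2(C)C=C[C@H]1[C@@H]3[O+]2[CH-]C(=O)O[C@@]3(C)CCC=C | intermediate
23 | bridged lactone: cis-fused hexahydroisobenzofuran with 11,12-alkene, C9 carboxyl lactonised on the C3 oxygen | CC(C)(C)[Si](c1ccccc1)(c1ccccc1)OC[C@H](C)[C@@H]1CC(C)=C[C@@H]2[C@H]1[C@@H]3O[C@H]2C(=O)O[C@@]3(C)CCC=C | intermediate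
24 | (2-methylallyl) phenyl sulfone | CC(=C)CS(=O)(=O)c1ccccc1 | starting material
25 | lithium C9-carboxylate with free C3 hydroxyl | CC(C)(C)[Si](c1ccccc1)(c1ccccc1)OC[C@H](C)[C@@H]1CC(C)=C[C@@H]2[C@H]1[C@H](O[C@H]2C([O-])=O)[C@@](C)(O)CCC=C.[Li+] | intermediate
26 | 2,9-cis furan with C9 methallyl and C3 (methyl, butenyl) carbinol | CC(C)(C)[Si](c1ccccc1)(c1ccccc1)OC[C@H](C)[C@@H]1CC(C)=C[C@@H]2[C@H]1[C@H](O[C@H]2CC(C)=C)[C@@](C)(O)CCC=C | intermediate
27 | (6Z)-oxonene with free C3 hydroxyl | CC(C)(C)[Si](c1ccccc1)(c1ccccc1)OC[C@H](C)[C@@H]1CC(C)=C[C@@H]2[C@H]1[C@@H]3O[C@H]2C/C(C)=C\CC[C@]3(C)O | intermediate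
28 | C3 O-dimethylsilyl (Si–H) ether of 27 | CC(C)(C)[Si](c1ccccc1)(c1ccccc1)OC[C@H](C)[C@@H]1CC(C)=C[C@@H]2[C@H]1[C@@H]3O[C@H]2C/C(C)=C\CC[C@]3(C)O[SiH](C)C | intermediate
29 | cyclic siloxane bridging the C3 oxygen and C6 | CC(C)(C)[Si](c1ccccc1)(c1ccccc1)OC[C@H](C)[C@@H]1CC(C)=C[C@@H]2[C@H]1[C@@H]3O[C@H]2C[C@@H](C)[C@H]4CC[C@]3(C)O[Si]4(C)C | intermediate
30 | C3/C6 diol with C7 methyl set | CC(C)(C)[Si](c1ccccc1)(c1ccccc1)OC[C@H](C)[C@@H]1CC(C)=C[C@@H]2[C@H]1[C@@H]3O[C@H]2C[C@@H](C)[C@H](O)CC[C@]3(C)O | intermediate
31 | C6 methyl ether | CC(C)(C)[Si](c1ccccc1)(c1ccccc1)OC[C@H](C)[C@@H]1CC(C)=C[C@@H]2[C@H]1[C@@H]3O[C@H]2C[C@@H](C)[C@H](OC)CC[C@]3(C)O | intermediate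
32 | C16 primary alcohol (C3, C16 diol) | OC[C@H](C)[C@@H]1CC(C)=C[C@@H]2[C@H]1[C@@H]3O[C@H]2C[C@@H](C)[C@H](OC)CC[C@]3(C)O | intermediate
33 | C16 triflate | FC(F)(F)S(=O)(=O)OC[C@H](C)[C@@H]1CC(C)=C[C@@H]2[C@H]1[C@@H]3O[C@H]2C[C@@H](C)[C@H](OC)CC[C@]3(C)O | intermediate
34 | tetracyclic 11,12-alkene (oxepane closed) | CO[C@@H]1CC[C@]2(C)OC[C@H](C)[C@@H]3CC(C)=C[C@@H]4[C@H]3[C@@H]2O[C@H]4C[C@H]1C | intermediate
35 | C11 alkylborane | CO[C@@H]1CC[C@]2(C)OC[C@H](C)[C@@H]3C[C@@H](C)[C@H](B)[C@@H]4[C@H]3[C@@H]2O[C@H]4C[C@H]1C | intermediate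
36 | 11-epi alcohol (OH trans to the C12 methyl) | CO[C@@H]1CC[C@]2(C)OC[C@H](C)[C@@H]3C[C@@H](C)[C@H](O)[C@@H]4[C@H]3[C@@H]2O[C@H]4C[C@H]1C | intermediate
37 | C11 ketone | CO[C@@H]1CC[C@]2(C)OC[C@H](C)[C@@H]3C[C@@H](C)C(=O)[C@@H]4[C@H]3[C@@H]2O[C@H]4C[C@H]1C | intermediate
38 | C11 alcohol (OH cis to the C12 methyl) | CO[C@@H]1CC[C@]2(C)OC[C@H](C)[C@@H]3C[C@@H](C)[C@@H](O)[C@@H]4[C@H]3[C@@H]2O[C@H]4C[C@H]1C | intermediate
39 | CNP0289153.2 | CO[C@@H]1CC[C@]2(C)OC[C@H](C)[C@@H]3C[C@@H](C)[C@@H](OC(C)=O)[C@@H]4[C@H]3[C@@H]2O[C@H]4C[C@H]1C | target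

**Total step count:** 22 steps.
**Longest linear sequence:** 21 steps (5 → 39, steps 2–22).

**Steps most likely to fail**

Step 12 (Proposed new method). The carbenoid may be consumed by C–H insertion next to the ester oxygen before the hindered bridging oxygen captures it, or the ylide may collapse by a [1,2] shift of C12 instead of bonding at C10. The fallback is ionic and uses known reaction types. It sets out from 19: acetoacetylation with 2,2,6-trimethyl-4H-1,3-dioxin-4-one in hot xylene would give β-keto ester F1. A catalytic Lewis acid (Bi(OTf)3, CH2Cl2) would ionise the strained tertiary allylic ether and let the tethered enol attack C10 on the face the oxygen leaves, giving hydroxy keto lactone F2. Iodine/Na2CO3 oxidative cyclisation (α-iodination, then displacement by the C2 hydroxyl) would close the tetrahydrofuran as α-acetyl lactone F3. Retro-Claisen deacetylation (K2CO3, MeOH) would bring the sequence back to the route at 23.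

Step 13. The C9 radical may be trapped on the wrong face, or be reduced or cyclise onto the butenyl group before allyl transfer, so that the C9 configuration or the material is lost. The fallback keeps the C9–carbon bond and the configuration set by the tether. It sets out from 23: DIBAL-H at −78 °C would give lactol F4, and 2-propenylmagnesium bromide would open it to allylic alcohol F5. Methyl chloroformate/pyridine would give the secondary allylic carbonate F6. Pd(OAc)2/n-Bu3P/ammonium formate (Tsuji–Trost-type formate reduction, hydride to the more substituted allyl terminus) would give the methallyl group and return to the route at 26.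

Step 15. Hydrosilylation of the trisubstituted ring alkene may be too slow, so that Si–H is lost or the alkene migrates before addition.

**Further compounds**

F1 | step 12 | acetoacetate of 19 | CC(C)(C)[Si](c1ccccc1)(c1ccccc1)OC[C@H](C)[C@@H]1C[C@]2(C)C=C[C@H]1[C@@H]([C@@](C)(OC(=O)CC(C)=O)CCC=C)O2
F2 | step 12 | seven-membered keto lactone with C9–C10 bond and free C2 hydroxyl | CC(C)(C)[Si](c1ccccc1)(c1ccccc1)OC[C@H](C)[C@@H]1CC(C)=C[C@@H]2[C@H]1[C@H](O)[C@](C)(CCC=C)OC(=O)C2C(C)=O
F3 | step 12 | 9-acetyl derivative of bridged lactone 23 | CC(C)(C)[Si](c1ccccc1)(c1ccccc1)OC[C@H](C)[C@@H]1CC(C)=C[C@@H]2[C@H]1[C@@H]3O[C@@]2(C(C)=O)C(=O)O[C@@]3(C)CCC=C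
F4 | step 13 | lactol from 23 | CC(C)(C)[Si](c1ccccc1)(c1ccccc1)OC[C@H](C)[C@@H]1CC(C)=C[C@@H]2[C@H]1[C@@H]3O[C@H]2C(O)O[C@@]3(C)CCC=C
F5 | step 13 | C8 allylic alcohol (2-propenyl carbinol) with free C3 hydroxyl | CC(C)(C)[Si](c1ccccc1)(c1ccccc1)OC[C@H](C)[C@@H]1CC(C)=C[C@@H]2[C@H]1[C@H](O[C@H]2C(O)C(C)=C)[C@@](C)(O)CCC=C
F6 | step 13 | C8 methyl carbonate of F5 | CC(C)(C)[Si](c1ccccc1)(c1ccccc1)OC[C@H](C)[C@@H]1CC(C)=C[C@@H]2[C@H]1[C@H](O[C@H]2C(OC(=O)OC)C(C)=C)[C@@](C)(O)CCC=C
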